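At 250 µM of added ligand, flask alpha holds 8.33 times the added ligand of flask gamma, and the other charges are the same, so a repeat of this series is a comparison of what that ligand takes away.

in all of them: substrate 20 mM; coupling partner 2.50 equiv; free catalyst 0.12 mol%; second catalyst 2.4 mol%; time 15 d
- gamma: added ligand 30 µM
- beta: added ligand 60 µM
- theta: added ligand 120 µM
- alpha: added ligand 250 µM

    coupling partner + catalyst intermediate → second catalyst + target (k1 = 474 M⁻¹ h⁻¹)
    substrate + free catalyst ⇌ free catalyst + open intermediate (K2 = 1.9, k2 = 912 M⁻¹ h⁻¹)
    second catalyst + open intermediate ⇌ catalyst intermediate (K3 = 2.56 M⁻¹, k3 = 732 M⁻¹ h⁻¹)
    free catalyst + added ligand ⇌ idle complex, settled at all times (K4 = 32000 M⁻¹)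

* amount of target at the end, in percent of the substrate charged for gamma, beta, theta, alpha, in this order
* the course of these numbers from the first flask to the last (falls all the way / rises, then falls / rises all the way / falls, then rises / hardly changes)

- "hardly changes" means that all values lie within two and a half points (for a concentration: within two and a half percent of the largest)
- run time (gamma): 15 d

I turned the constants into times at the charged amounts. Free catalyst stays in fast balance with added ligand, so I solved that balance first: of 24.0 µM catalyst, gamma keeps 14.5 µM free, and beta, theta and alpha keep 9.74 µM, 5.64 µM and 2.88 µM. Free catalyst is constant during a run, so substrate opens in a pseudo-first-order step. Its constant k_open is the rate constant of opening times free catalyst, 0.01322 h⁻¹ in gamma, and the way back is 1.9 times slower.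

Second catalyst takes open intermediate at 0.351 h⁻¹. I set coupling partner at a round mean for a run, 38.0 mM, below its charge. Catalyst intermediate then falls back at 286 h⁻¹ and goes on at 18.0 h⁻¹, so it falls back faster than it goes on. The net capture constant k_cap is the taking constant times the share that goes on, 0.02082 h⁻¹.

For this chain I defined the passage time τ, the mean time a substrate molecule needs to become target: the opening time, which is the reciprocal of k_open, plus a tail, which is the reciprocal of k_cap times one plus the reciprocal of the opening equilibrium constant, the extra part counting the trips back. The tail is 73.3 h in each flask, and added ligand enters through the opening time. So τ is 149 h in gamma, 186 h in beta, 268 h in theta and 454 h in alpha. The chain has two characteristic times, which add up to τ and whose product is the opening time times the reciprocal of k_cap. The longer one, T, is 118 h in gamma, 150 h in beta, 226 h in theta and 409 h in alpha. I dropped the term of the shorter time, which in gamma is 31.0 h, far below the run time. What has not become target is then T over the difference of the two times, multiplied by e to the power of minus run time over T. That gave me 0.936, 0.881, 0.751 and 0.535 as fractions of the substrate charged, a row that falls all the way.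

The forecast gave 93%, 88.5%, 76% and 55%, a course that falls all the way, holding that “more ligand can only slow the reaction”. My figure for alpha stands below its figure.

The simulation gave 92.9%, 87.6%, 75.1% and 54.0%, a course that falls all the way, as the forecast said. In gamma the opening time of 75.6 h and the tail of 73.3 h are close, and at 7.50 d open intermediate stood at 11.5% beside substrate at 17.0%. In alpha the opening time of 380 h is longer than the tail, and at 15.0 d open intermediate stood at 5.14% beside substrate at 40.8%.

The constants are assumed; the result is computed.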